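**Plan**

1. Labdane numbering is used; the target is (13R)-6β-acetoxy-9α,13:15,16-diepoxylabd-14-en-7-one with an 8α-methyl group (5S,6S,8S,9R,10S,13R).
2. Retrosynthetic cuts, in order: the C6 acetate; the C14=C15 enol ether (lactol dehydration); C7=O and C6–O of ring B (back to a 7-ene); O–C16 of ring D (Baeyer–Villiger, back to a cyclobutanone spiro at C13); C13–C14 and C15–C16 of the cyclobutane plus the C13=CH2 carbon; then C9–O and C11–C12 of a C9 spirolactone, which leads to drima-7,9(11)-diene and (−)-sclareol.
3. Forward order: rings A and B come from sclareol; the oxolane (ring C) is closed as a spiro γ-lactone at C9; a cyclobutanone is spiro-fused at C13; ring D arises from it by ring expansion; ring B is oxidised last.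
4. Enabling feature: ring D is a 2,3-dihydrofuran spiro at C13 (O–C16H2–C13–C14H=C15), the enol ether of a β,β-disubstituted γ-lactone. C13 carries two CH2 arms that are constitutionally identical in the cyclobutanone C13–C14H2–C15(=O)–C16H2, so oxygen insertion next to one arm creates the C13 stereocentre.
5. Stereochemistry: C5 and C10 from sclareol; C9 by α-face lactone closure; C13 by the chiral phosphoric acid; C6 by α-face hydride delivery; C8 by equilibration to the equatorial methyl.

Key step: step 8

Assumption: the route is written for the enantiomer of the phosphoric acid that makes the methylene on the C8 face of the oxolane migrate; the sense of induction for a spiro 3,3-disubstituted cyclobutanone cannot be predicted safely, and this enantiomer is identified in a first screen.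

**Route**

Step 1
Reactants: 1 (−)-sclareol
Product: 4 8α-hydroxy-14,15-dinorlabdan-13-one, via 14,15-diol 2 (not isolated), via hydroxy aldehyde 3 (not isolated)
Conditions: OsO4 (cat.), NaIO4 (excess), THF–H2O, rt
Reagents that add atoms: none
Why: Lemieux–Johnson oxidation, in which OsO4 dihydroxylates the only alkene and periodate cleaves the resulting triol unit twice (C14–C15, then the α-hydroxy aldehyde), leaving the C13 methyl ketone while the tertiary 8α-hydroxyl and the ring stereocentres are untouched.

Step 2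
Reactants: 4 8α-hydroxy-14,15-dinorlabdan-13-one
Product: 5 drim-9(11)-en-8α-ol
Conditions: hν (medium-pressure Hg lamp, Pyrex), hexane, rt
Reagents that add atoms: none
Why: Norrish type 2 cleavage, in which the excited C13 ketone abstracts the γ-hydrogen at C9 through a six-membered transition state and the 1,4-biradical breaks C11–C12 to give the exocyclic C9=C11 alkene and acetone enol, with C8 unchanged.

Step 3
Reactants: 5 drim-9(11)-en-8α-ol
Product: 6 drima-7,9(11)-diene
Conditions: Burgess reagent, benzene, 50 °C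
Reagents that add atoms: none
Why: Burgess dehydration of a tertiary allylic alcohol, in which the sulfamate ionises to the C8–C9–C11 allyl cation and loss of the axial 7α-hydrogen (Zaitsev, endocyclic, conjugated) should give the 7,9(11)-diene in preference to the 8(12),9(11)-isomer.

Step 4
Reactants: 6 drima-7,9(11)-diene; 7 acetic acid
Product: 8 (9R)-9α-hydroxy-14,15,16-trinorlabd-7-en-13-oic acid 13,9-lactone
Conditions: Mn(OAc)3·2H2O (2.5 equiv), KOAc, AcOH–Ac2O, 90 °C
Reagents that add atoms: acetic acid (7), CC(=O)O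
Why: Oxidative radical carbolactonisation with trivalent manganese acetate, in which the carboxymethyl radical adds to the unhindered C11 terminus, the C7–C9 allyl radical is oxidised to the cation and the tethered carboxyl closes the five-membered lactone at C9 from the α-face (axial, anti to the 10β-methyl), which sets the 9α-oxygen and leaves the 7-ene.

Step 5
Reactants: 8 (9R)-9α-hydroxy-14,15,16-trinorlabd-7-en-13-oic acid 13,9-lactone
Product: 9 9α,13-epoxy-15,16-dinorlabda-7,13(14)-diene
Conditions: Cp2TiMe2, toluene, 70 °C, dark; filtration through basic Al2O3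
Reagents that add atoms: dimethyltitanocene Cp2TiMe2, [CH3-].[CH3-].[Ti+4].[cH-]1cccc1.[cH-]1cccc1
Why: Petasis methylenation, in which Cp2TiMe2 loses methane to Cp2Ti=CH2 and this converts the lactone carbonyl into the exocyclic enol ether by [2+2] addition and cycloreversion without touching the 7-ene or the allylic C9–O bond.

Step 6
Reactants: 9 9α,13-epoxy-15,16-dinorlabda-7,13(14)-diene; 10 trichloroacetyl chloride
Product: 12 14,14-dichloro-9α,13-epoxy-15,16-cyclolabd-7-en-15-one (C13 epimers), via dichloroketene 11 (not isolated)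
Conditions: Cl3CCOCl, Zn–Cu couple, DME–Et2O, 0 °C to rt
Reagents that add atoms: trichloroacetyl chloride (10), ClC(Cl)(Cl)C(Cl)=O, reacting as dichloroketene ClC(Cl)=C=O
Why: Ketene–enol ether [2+2] cycloaddition, in which dichloroketene adds to the electron-rich exocyclic enol ether with its carbonyl carbon on the CH2 terminus and CCl2 on C13 while the hindered 7-ene stays inert; the C13 epimers converge in the next step.

Step 7
Reactants: 12 14,14-dichloro-9α,13-epoxy-15,16-cyclolabd-7-en-15-one
Product: 13 9α,13-epoxy-15,16-cyclolabd-7-en-15-one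
Conditions: Zn dust, AcOH, rt
Reagents that add atoms: none
Why: Reductive dechlorination of an α,α-dichloroketone with zinc in acetic acid, where the zinc enolates are protonated before they can expel the β-alkoxy group and removal of both chlorines makes the two arms on C13 identical, so C13 is no longer a stereocentre.

Step 8
Reactants: 13 9α,13-epoxy-15,16-cyclolabd-7-en-15-one
Product: 15 (13R)-9α,13-epoxylabd-7-en-15,16-olide, via Criegee adduct 14 (not isolated)
Conditions: 30% aq. H2O2 (1.5 equiv), 3,3'-bis(2,4,6-triisopropylphenyl)-1,1'-binaphthyl-2,2'-diyl hydrogen phosphate (10 mol%, as the single enantiomer that gives the 13R lactone), CHCl3, −40 °C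
Reagents that add atoms: hydrogen peroxide, OO
Why: The phosphoric acid hydrogen-bonds both the strained ketone and H2O2, the peroxide adds to C15 to give the Criegee adduct 14, and one ring methylene then shifts from C15 to oxygen, antiperiplanar to the breaking O–O bond, as water leaves. The closest known reaction type is the chiral-phosphoric-acid-catalysed Baeyer–Villiger desymmetrisation of prochiral 3-substituted cyclobutanones with aqueous H2O2. Ring D is not closed by a cyclisation but arises by 1,2-shift ring expansion of the four-membered ketone to the five-membered lactone, the new bond being O–C16. C13 becomes a stereocentre only because one of its two CH2 arms now carries oxygen, and 13R results when the methylene on the C8 face of the oxolane migrates; this choice is made by the chiral phosphate held in the Criegee adduct, since the bias from C9 is small. The step needs group selectivity between two diastereotopic but constitutionally identical methylenes and chemoselectivity over the 7-ene; the substrate secures the second through ring strain (the cyclobutanone reacts at −40 °C, the trisubstituted alkene is inert to H2O2) and helps the first because O9 and C12 on C13 differ in size and hydrogen-bond acceptor ability. Should both products form, they are diastereomers and can be separated.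

Step 9
Reactants: 15 (13R)-9α,13-epoxylabd-7-en-15,16-olide
Product: 16 (13R)-9α,13-epoxy-6-oxolabd-7-en-15,16-olide
Conditions: CrO3, 3,5-dimethylpyrazole, CH2Cl2, −20 °C
Reagents that add atoms: chromium trioxide CrO3, O=[Cr](=O)=O
Why: Allylic oxidation with the CrO3–3,5-dimethylpyrazole complex, in which C6 is the only allylic ring methylene (C9 is quaternary) and is oxidised to the conjugated 7-en-6-one while the lactone and the fully substituted ether carbons C9 and C13 are inert.

Step 10
Reactants: 16 (13R)-9α,13-epoxy-6-oxolabd-7-en-15,16-olide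
Product: 17 (13R)-9α,13:15,16-diepoxylabd-7-ene-6β,15-diol (lactol anomers)
Conditions: i-Bu2AlH (2.3 equiv), CH2Cl2, −78 °C; aq. potassium sodium tartrate work-up
Reagents that add atoms: none
Why: Hydride reduction with i-Bu2AlH at low temperature, in which the γ-lactone stops at the aluminium lactolate and the enone is reduced 1,2 from the α-face because the 4β- and 10β-methyl groups block the β-face, which sets the axial 6β-hydroxyl.

Step 11
Reactants: 17 (13R)-9α,13:15,16-diepoxylabd-7-ene-6β,15-diol
Product: 18 (13R)-6β,15-bis(tert-butyldimethylsilyloxy)-9α,13:15,16-diepoxylabd-7-ene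
Conditions: TBSOTf, 2,6-lutidine, CH2Cl2, −78 to 0 °C
Reagents that add atoms: tert-butyldimethylsilyl triflate, CC(C)(C)[Si](C)(C)OS(=O)(=O)C(F)(F)F
Why: Silyl ether formation with a silyl triflate and a hindered base, which is reactive enough for the crowded axial 6β-hydroxyl and caps the hemiacetal hydroxyl as a silyl acetal in the same operation.

Step 12
Reactants: 18 (13R)-6β,15-bis(tert-butyldimethylsilyloxy)-9α,13:15,16-diepoxylabd-7-ene
Product: 20 (13R)-6β,15-bis(tert-butyldimethylsilyloxy)-9α,13:15,16-diepoxy-8β-methyl(8αH)-labdan-7α-ol, via 7α-boryl adduct 19 (not isolated)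
Conditions: BH3·SMe2, THF, 0 °C to rt; then NaBO3·4H2O, H2O, rt
Reagents that add atoms: sodium perborate NaBO3, [Na+].[O-]OB=O
Why: Hydroboration–oxidation, a syn anti-Markovnikov addition in which boron goes to the less substituted C7 and hydrogen to C8 from the α-face (opposite the 10β-methyl and the 6β-silyloxy group), giving the 7α-alcohol with the C8 methyl forced axial (β), and perborate oxidises the C–B bond with retention.

Step 13
Reactants: 20 (13R)-6β,15-bis(tert-butyldimethylsilyloxy)-9α,13:15,16-diepoxy-8β-methyl(8αH)-labdan-7α-ol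
Product: 22 (13R)-6β,15-bis(tert-butyldimethylsilyloxy)-9α,13:15,16-diepoxy-8α-methyl(8βH)-labdan-7-one, via 8β-methyl ketone 21 (not isolated)
Conditions: Dess–Martin periodinane, NaHCO3, CH2Cl2, rt; filtration; then DBU, toluene, rt
Reagents that add atoms: none
Why: Dess–Martin oxidation followed by base-mediated epimerisation through the C7–C8 enolate, in which the axial 8β-methyl (1,3-diaxial to the 10β-methyl) is moved by β-face reprotonation to the equatorial 8α position of the target, while H-6 is screened by its own silyloxy group and the 4α-methyl group, so that C6 should enolise more slowly.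

Step 14
Reactants: 22 (13R)-6β,15-bis(tert-butyldimethylsilyloxy)-9α,13:15,16-diepoxy-8α-methyl(8βH)-labdan-7-one
Product: 23 (13R)-6β,15-dihydroxy-9α,13:15,16-diepoxylabdan-7-one (8α-methyl; lactol anomers)
Conditions: HF·pyridine, pyridine, THF, 0 °C to rt
Reagents that add atoms: none
Why: Fluoride-driven desilylation under pyridine buffering, which frees the hemiacetal and the 6β-hydroxyl without a base strong enough to enolise the ketone or an acid strong enough to open the β-alkoxy ketone.

Step 15
Reactants: 23 (13R)-6β,15-dihydroxy-9α,13:15,16-diepoxylabdan-7-one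
Product: 25 (13R)-6β-hydroxy-9α,13:15,16-diepoxylabd-14-en-7-one, via 15-mesylate 24 (not isolated)
Conditions: MsCl (1.5 equiv), Et3N, CH2Cl2, −40 °C to rt
Reagents that add atoms: none
Why: Lactol dehydration by mesylation–elimination, in which the unhindered hemiacetal hydroxyl is sulfonylated, the anomeric mesylate ionises to the oxocarbenium ion and triethylamine removes H-14 to give the 2,3-dihydrofuran, whereas the axial 6β-hydroxyl (between the 4β- and 10β-methyl groups, next to the ketone) should not react at low temperature.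

Step 16
Reactants: 25 (13R)-6β-hydroxy-9α,13:15,16-diepoxylabd-14-en-7-one
Product: 26 (13R)-6β-acetoxy-9α,13:15,16-diepoxylabd-14-en-7-one
Conditions: Ac2O, DMAP, pyridine, CH2Cl2, rt
Reagents that add atoms: acetic anhydride, CC(=O)OC(C)=O
Why: DMAP-catalysed acylation of the hindered axial 6β-hydroxyl with acetic anhydride under basic conditions that the acid-labile enol ether and spiro ether tolerate.

**Compound list**

1 | (−)-sclareol, (13R)-labd-14-ene-8α,13-diol | C1C[C@@](C)(O)[C@H](CC[C@@](C)(O)C=C)[C@@]2(C)CCCC(C)(C)[C@H]12 | starting material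
2 | (13R)-labdane-8α,13,14,15-tetrol (C14 epimers) | C1C[C@@](C)(O)[C@H](CC[C@@](C)(O)C(O)CO)[C@@]2(C)CCCC(C)(C)[C@H]12 | intermediate (not isolated)
3 | (13R)-8α,13-dihydroxy-15-norlabdan-14-al | C1C[C@@](C)(O)[C@H](CC[C@@](C)(O)C=O)[C@@]2(C)CCCC(C)(C)[C@H]12 | intermediate (not isolated)
4 | 8α-hydroxy-14,15-dinorlabdan-13-one | C1C[C@@](C)(O)[C@H](CCC(C)=O)[C@@]2(C)CCCC(C)(C)[C@H]12 | intermediate
5 | drim-9(11)-en-8α-ol | C1C[C@@](C)(O)C(=C)[C@@]2(C)CCCC(C)(C)[C@H]12 | intermediate
6 | drima-7,9(11)-diene | C1C=C(C)C(=C)[C@@]2(C)CCCC(C)(C)[C@H]12 | intermediate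
7 | acetic acid | CC(=O)O | starting material
8 | (9R)-9α-hydroxy-14,15,16-trinorlabd-7-en-13-oic acid 13,9-lactone (γ-lactone spiro at C9) | C1C=C(C)[C@]2(CCC(=O)O2)[C@@]2(C)CCCC(C)(C)[C@H]12 | intermediate
9 | 9α,13-epoxy-15,16-dinorlabda-7,13(14)-diene (2-methyleneoxolane spiro at C9) | C1C=C(C)[C@]2(CCC(=C)O2)[C@@]2(C)CCCC(C)(C)[C@H]12 | intermediate
10 | trichloroacetyl chloride | ClC(Cl)(Cl)C(Cl)=O | starting material
11 | dichloroketene | ClC(Cl)=C=O | intermediate (not isolated)
12 | 14,14-dichloro-9α,13-epoxy-15,16-cyclolabd-7-en-15-one (C13 epimers) | C1C=C(C)[C@]2(CCC3(CC(=O)C3(Cl)Cl)O2)[C@@]2(C)CCCC(C)(C)[C@H]12 | intermediate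
13 | 9α,13-epoxy-15,16-cyclolabd-7-en-15-one (3-oxocyclobutane spiro at C13) | C1C=C(C)[C@]2(CCC3(CC(=O)C3)O2)[C@@]2(C)CCCC(C)(C)[C@H]12 | intermediate
14 | 15-hydroperoxy-9α,13-epoxy-15,16-cyclolabd-7-en-15-ol (Criegee adduct) | C1C=C(C)[C@]2(CCC3(CC(O)(OO)C3)O2)[C@@]2(C)CCCC(C)(C)[C@H]12 | intermediate (not isolated)
15 | (13R)-9α,13-epoxylabd-7-en-15,16-olide | C1C=C(C)[C@]2(CC[C@]3(CC(=O)OC3)O2)[C@@]2(C)CCCC(C)(C)[C@H]12 | intermediate
16 | (13R)-9α,13-epoxy-6-oxolabd-7-en-15,16-olide | O=C1C=C(C)[C@]2(CC[C@]3(CC(=O)OC3)O2)[C@@]2(C)CCCC(C)(C)[C@H]12 | intermediate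
17 | (13R)-9α,13:15,16-diepoxylabd-7-ene-6β,15-diol (lactol anomers) | O[C@@H]1C=C(C)[C@]2(CC[C@]3(CC(O)OC3)O2)[C@@]2(C)CCCC(C)(C)[C@H]12 | intermediate
18 | (13R)-6β,15-bis(tert-butyldimethylsilyloxy)-9α,13:15,16-diepoxylabd-7-ene | CC(C)(C)[Si](C)(C)O[C@@H]1C=C(C)[C@]2(CC[C@]3(CC(O[Si](C)(C)C(C)(C)C)OC3)O2)[C@@]2(C)CCCC(C)(C)[C@H]12 | intermediate
19 | 7α-boryl adduct of 18 (7α-BH2, 8β-methyl) | CC(C)(C)[Si](C)(C)O[C@@H]1[C@@H](B)[C@H](C)[C@]2(CC[C@]3(CC(O[Si](C)(C)C(C)(C)C)OC3)O2)[C@@]2(C)CCCC(C)(C)[C@H]12 | intermediate (not isolated)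
20 | (13R)-6β,15-bis(tert-butyldimethylsilyloxy)-9α,13:15,16-diepoxy-8β-methyl(8αH)-labdan-7α-ol | CC(C)(C)[Si](C)(C)O[C@@H]1[C@@H](O)[C@H](C)[C@]2(CC[C@]3(CC(O[Si](C)(C)C(C)(C)C)OC3)O2)[C@@]2(C)CCCC(C)(C)[C@H]12 | intermediate
21 | (13R)-6β,15-bis(tert-butyldimethylsilyloxy)-9α,13:15,16-diepoxy-8β-methyl(8αH)-labdan-7-one | CC(C)(C)[Si](C)(C)O[C@@H]1C(=O)[C@H](C)[C@]2(CC[C@]3(CC(O[Si](C)(C)C(C)(C)C)OC3)O2)[C@@]2(C)CCCC(C)(C)[C@H]12 | intermediate (not isolated)
22 | (13R)-6β,15-bis(tert-butyldimethylsilyloxy)-9α,13:15,16-diepoxy-8α-methyl(8βH)-labdan-7-one | CC(C)(C)[Si](C)(C)O[C@@H]1C(=O)[C@@H](C)[C@]2(CC[C@]3(CC(O[Si](C)(C)C(C)(C)C)OC3)O2)[C@@]2(C)CCCC(C)(C)[C@H]12 | intermediate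
23 | (13R)-6β,15-dihydroxy-9α,13:15,16-diepoxylabdan-7-one (8α-methyl; lactol anomers) | O[C@@H]1C(=O)[C@@H](C)[C@]2(CC[C@]3(CC(O)OC3)O2)[C@@]2(C)CCCC(C)(C)[C@H]12 | intermediate
24 | 15-O-methanesulfonate of 23 | O[C@@H]1C(=O)[C@@H](C)[C@]2(CC[C@]3(CC(OS(C)(=O)=O)OC3)O2)[C@@]2(C)CCCC(C)(C)[C@H]12 | intermediate (not isolated)
25 | (13R)-6β-hydroxy-9α,13:15,16-diepoxylabd-14-en-7-one (8α-methyl) | O[C@@H]1C(=O)[C@@H](C)[C@]2(CC[C@]3(C=COC3)O2)[C@@]2(C)CCCC(C)(C)[C@H]12 | intermediate
26 | (13R)-6β-acetoxy-9α,13:15,16-diepoxylabd-14-en-7-one (8α-methyl) | CC(=O)O[C@@H]1C(=O)[C@@H](C)[C@]2(CC[C@]3(C=COC3)O2)[C@@]2(C)CCCC(C)(C)[C@H]12 | target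

**Step count and risks**

Total step count: 16. Longest linear sequence: 16 steps (1 to 26); the route is fully linear.

Steps most likely to fail:

First, step 8. Discrimination between the two diastereotopic methylenes in the catalyst-bound Criegee adduct may be poor, or an uncatalysed background oxidation may compete, so that oxygen is inserted on both arms. The fallback keeps the Baeyer–Villiger disconnection but lets chlorine choose the migrating arm. It sets out from 12, whose two C13 epimers are diastereomers with constitutionally different arms. The epimer that carries CCl2 on the C10 face of the oxolane, (13S)-14,14-dichloro-9α,13-epoxy-15,16-cyclolabd-7-en-15-one F1 would be separated by chromatography and oxidised with 30% aq. H2O2 in AcOH at rt, where the strained, electron-poor cyclobutanone reacts and the trisubstituted 7-ene should not. The electron-poor CCl2 carbon migrates poorly, so oxygen should enter only on the CH2 side, which lies on the C8 face, to give (13S)-14,14-dichloro-9α,13-epoxylabd-7-en-15,16-olide F2 with the C13 arrangement of 15, the descriptor being S only because CCl2 outranks CH2O in the sequence rules. Zn dust in AcOH then removes both chlorines from F2 and the route is rejoined at 15. The other epimer of 12 can still be dechlorinated to 13 and used in step 8.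

Second, step 13. Enolisation may not stay confined to C8: it may extend to C6 and erode the axial 6β configuration, or the C7–C8 enolate may expel the C9 ether oxygen and open the oxolane. The fallback avoids any enolate and sets C8 by hydroxyl-directed hydrogenation; it sets out from 18. A Schenck ene reaction (O2, tetraphenylporphyrin, hν, CH2Cl2) from the α-face can take hydrogen only from the C17 methyl and should give (13R)-6β,15-bis(tert-butyldimethylsilyloxy)-9α,13:15,16-diepoxy-7α-hydroperoxylabd-8(17)-ene F3 as the allylic hydroperoxide. Ac2O/pyridine (Kornblum–DeLaMare-type dehydration) would convert F3 into (13R)-6β,15-bis(tert-butyldimethylsilyloxy)-9α,13:15,16-diepoxylabd-8(17)-en-7-one F4 and Luche reduction (NaBH4, CeCl3·7H2O, MeOH) from the α-face would then give (13R)-6β,15-bis(tert-butyldimethylsilyloxy)-9α,13:15,16-diepoxylabd-8(17)-en-7β-ol F5 in which the equatorial hydroxyl flanks the exocyclic alkene. Hydrogenation with [Ir(cod)(PCy3)(py)]PF6 and H2 in CH2Cl2 delivers hydrogen to C8 on the face of the 7β-hydroxyl and should give (13R)-6β,15-bis(tert-butyldimethylsilyloxy)-9α,13:15,16-diepoxy-8α-methyl(8βH)-labdan-7β-ol F6 with the 8α-methyl group in place. Dess–Martin oxidation of F6 then comes back to the route at 22.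

Third, step 4. The radical addition or the lactone closure may take another course (capture of the allyl cation at C7 or from the β-face, acid-induced isomerisation of the diene in hot acetic acid), or step 3 may not deliver the 7,9(11)-diene cleanly. The fallback builds the same spirolactone by ionic steps and sets out from 5, so it bypasses step 3 as well. A Johnson–Claisen rearrangement (triethyl orthoacetate, cat. propionic acid, 140 °C) would put the two-carbon ester on C11 and move the alkene to C8–C9, giving ethyl 14,15,16-trinorlabd-8-en-13-oate F7 as a tetrasubstituted alkene. Allylic oxidation of the ring methylene C7 of F7 (CrO3, 3,5-dimethylpyrazole) would give ethyl 7-oxo-14,15,16-trinorlabd-8-en-13-oate F8 and Luche reduction would give ethyl 7β-hydroxy-14,15,16-trinorlabd-8-en-13-oate F9 from which LiOH in THF–H2O frees 7β-hydroxy-14,15,16-trinorlabd-8-en-13-oic acid F10 as the hydroxy acid. Catalytic camphorsulfonic acid in CH2Cl2 would ionise the allylic alcohol of F10 to the same C7–C9 allyl cation, which the carboxyl closes at C9 from the α-face (dehydrative allylic lactonisation), coming back to the route at 8.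

Further compounds

F1 | step 8 | (13S)-14,14-dichloro-9α,13-epoxy-15,16-cyclolabd-7-en-15-one | C1C=C(C)[C@]2(CC[C@]3(C(Cl)(Cl)C(=O)C3)O2)[C@@]2(C)CCCC(C)(C)[C@H]12
F2 | step 8 | (13S)-14,14-dichloro-9α,13-epoxylabd-7-en-15,16-olide | C1C=C(C)[C@]2(CC[C@]3(C(Cl)(Cl)C(=O)OC3)O2)[C@@]2(C)CCCC(C)(C)[C@H]12
F3 | step 13 | (13R)-6β,15-bis(tert-butyldimethylsilyloxy)-9α,13:15,16-diepoxy-7α-hydroperoxylabd-8(17)-ene | CC(C)(C)[Si](C)(C)O[C@@H]1[C@@H](OO)C(=C)[C@]2(CC[C@]3(CC(O[Si](C)(C)C(C)(C)C)OC3)O2)[C@@]2(C)CCCC(C)(C)[C@H]12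
F4 | step 13 | (13R)-6β,15-bis(tert-butyldimethylsilyloxy)-9α,13:15,16-diepoxylabd-8(17)-en-7-one | CC(C)(C)[Si](C)(C)O[C@@H]1C(=O)C(=C)[C@]2(CC[C@]3(CC(O[Si](C)(C)C(C)(C)C)OC3)O2)[C@@]2(C)CCCC(C)(C)[C@H]12
F5 | step 13 | (13R)-6β,15-bis(tert-butyldimethylsilyloxy)-9α,13:15,16-diepoxylabd-8(17)-en-7β-ol | CC(C)(C)[Si](C)(C)O[C@@H]1[C@H](O)C(=C)[C@]2(CC[C@]3(CC(O[Si](C)(C)C(C)(C)C)OC3)O2)[C@@]2(C)CCCC(C)(C)[C@H]12
F6 | step 13 | (13R)-6β,15-bis(tert-butyldimethylsilyloxy)-9α,13:15,16-diepoxy-8α-methyl(8βH)-labdan-7β-ol | CC(C)(C)[Si](C)(C)O[C@@H]1[C@H](O)[C@@H](C)[C@]2(CC[C@]3(CC(O[Si](C)(C)C(C)(C)C)OC3)O2)[C@@]2(C)CCCC(C)(C)[C@H]12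
F7 | step 4 | ethyl 14,15,16-trinorlabd-8-en-13-oate | C1CC(C)=C(CCC(=O)OCC)[C@@]2(C)CCCC(C)(C)[C@H]12
F8 | step 4 | ethyl 7-oxo-14,15,16-trinorlabd-8-en-13-oate | C1C(=O)C(C)=C(CCC(=O)OCC)[C@@]2(C)CCCC(C)(C)[C@H]12
F9 | step 4 | ethyl 7β-hydroxy-14,15,16-trinorlabd-8-en-13-oate | C1[C@H](O)C(C)=C(CCC(=O)OCC)[C@@]2(C)CCCC(C)(C)[C@H]12
F10 | step 4 | 7β-hydroxy-14,15,16-trinorlabd-8-en-13-oic acid | C1[C@H](O)C(C)=C(CCC(=O)O)[C@@]2(C)CCCC(C)(C)[C@H]12
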